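Everything rests on cutting the C2′–C3′ bond of the octyl chain on ring carbon C6 (chain atoms C1′–C8′) and reading the ethyl branch on C2′ as a reduced vinyl group. C2′ then is the γ-carbon of an (E)-but-2-enyl phosphate attached to quaternary C6 of the finished 1,2-dioxane. One ligand-controlled, copper-catalysed SN2′ allylic alkylation with bis[(2S)-2-methylhexyl]zinc joins the two halves, forms this bond with allylic transposition and sets C2′. The precursor is thus a linear allylic phosphate on the intact peroxide core; the ring itself comes from ozonolysis in methanol, mesylate displacement by the hydroperoxide and a peroxycarbenium allylation that fixes C6. Diimide reduction, desilylation and oxidation finish the acid.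

Key step: step 14

Remarks and assumptions (one line each):
- Locants: the dioxane is numbered as in the target throughout (O1, O2, C3 with the two-carbon arm, C4 with ethyl, C5, quaternary C6).
- 2-(Bromomethyl)but-1-ene (8) is taken as a catalogue compound; otherwise it is one step from 2-methylidenebutan-1-ol with PBr3.
- The (4S) auxiliary in 12 is written for the chelated transition-state model of the titanium acetate aldol; if the sense is the opposite, the (4R) auxiliary is used and nothing else changes.
- The NHC ligand enantiomer in step 14 is the one that delivers the alkyl group to the face giving (2′S); both ligand enantiomers are accessible and the choice changes no structure below.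

Step 1
Reactants: 1 (R)-3-bromo-2-methylpropan-1-ol; 2 n-propylmagnesium chloride
Product: 3 (S)-2-methylhexan-1-ol
Conditions: 2 (3 equiv), Li2CuCl4 (3 mol %), THF, −78 °C → rt; aq. NH4Cl
Reagents that add atoms: none
Why: Copper-catalysed Kochi sp3–sp3 coupling of the primary bromide (the first equivalent of Grignard reagent only deprotonates the alcohol); the chiral-pool stereocentre is not touched and changes from R to S only through CIP priorities.

Step 2
Reactants: 3 (S)-2-methylhexan-1-ol
Product: 4 (S)-1-iodo-2-methylhexane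
Conditions: I2, PPh3, imidazole, CH2Cl2, 0 °C → rt
Reagents that add atoms: iodine (II)
Why: Garegg–Samuelsson (Appel-type) iodination of a primary alcohol, which leaves the β-stereocentre untouched.

Step 3
Reactants: 5 (R)-4-benzyl-1,3-oxazolidin-2-one; 6 butanoyl chloride
Product: 7 (R)-4-benzyl-3-butanoyl-1,3-oxazolidin-2-one
Conditions: n-BuLi, THF, −78 °C; then 6
Reagents that add atoms: none
Why: N-Acylation of the lithiated oxazolidinone, the standard entry to an Evans imide.

Step 4
Reactants: 7 (R)-4-benzyl-3-butanoyl-1,3-oxazolidin-2-one; 8 2-(bromomethyl)but-1-ene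
Product: 9 (4R)-4-benzyl-3-[(2S)-2-ethyl-4-methylidenehexanoyl]-1,3-oxazolidin-2-one
Conditions: NaHMDS, THF, −78 °C; then 8, −78 → −40 °C
Reagents that add atoms: none
Why: Evans asymmetric alkylation, in which the chelated Z-sodium enolate is attacked by the reactive allylic bromide on the face opposite the benzyl group, setting the future ring carbon C4 as (S).

Step 5
Reactants: 9 (4R)-4-benzyl-3-[(2S)-2-ethyl-4-methylidenehexanoyl]-1,3-oxazolidin-2-one
Product: 10 (2S)-2-ethyl-4-methylidenehexan-1-ol
Conditions: LiBH4, MeOH (1 equiv), Et2O, 0 °C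
Reagents that add atoms: none
Why: Reductive cleavage of the imide at the exocyclic carbonyl group, which releases the auxiliary without epimerisation.

Step 6
Reactants: 10 (2S)-2-ethyl-4-methylidenehexan-1-ol
Product: 11 (2S)-2-ethyl-4-methylidenehexanal
Conditions: Dess–Martin periodinane, NaHCO3, CH2Cl2, 0 °C → rt; used at once
Reagents that add atoms: none
Why: Buffered Dess–Martin oxidation is neutral enough to keep the α-stereocentre of the aldehyde intact.

Step 7
Reactants: 11 (2S)-2-ethyl-4-methylidenehexanal; 12 (4S)-3-acetyl-4-benzyl-1,3-thiazolidine-2-thione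
Product: 13 (3R,4S)-1-[(4S)-4-benzyl-2-sulfanylidene-1,3-thiazolidin-3-yl]-4-ethyl-3-hydroxy-6-methylideneoctan-1-one
Conditions: 12, TiCl4, i-Pr2NEt, CH2Cl2, −40 °C; then 11, −78 °C
Reagents that add atoms: none
Why: Nagao–Fujita-type titanium acetate aldol reaction through a chelated chair transition state, in which the auxiliary (reagent control) selects the aldehyde face and sets the carbinol as (3R), anti to the C4 ethyl group.

Step 8
Reactants: 13 (3R,4S)-1-[(4S)-4-benzyl-2-sulfanylidene-1,3-thiazolidin-3-yl]-4-ethyl-3-hydroxy-6-methylideneoctan-1-one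
Product: 14 (3R,4S)-4-ethyl-6-methylideneoctane-1,3-diol
Conditions: NaBH4, THF/EtOH, 0 °C → rt
Reagents that add atoms: none
Why: The activated N-acyl thiazolidinethione is reduced by borohydride to the primary alcohol with release of the auxiliary and no change at the stereocentres.

Step 9
Reactants: 14 (3R,4S)-4-ethyl-6-methylideneoctane-1,3-diol
Product: 15 (3R,4S)-1-[(tert-butyldiphenylsilyl)oxy]-4-ethyl-6-methylideneoctan-3-ol
Conditions: TBDPSCl (1.05 equiv), imidazole, CH2Cl2, 0 °C
Reagents that add atoms: tert-butylchlorodiphenylsilane (CC(C)(C)[Si](Cl)(c1ccccc1)c1ccccc1)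
Why: The bulky silyl chloride reacts selectively with the primary hydroxyl group of the 1,3-diol.

Step 10
Reactants: 15 (3R,4S)-1-[(tert-butyldiphenylsilyl)oxy]-4-ethyl-6-methylideneoctan-3-ol
Product: 16 (3R,4S)-1-[(tert-butyldiphenylsilyl)oxy]-4-ethyl-6-methylideneoctan-3-yl methanesulfonate
Conditions: MsCl, Et3N, CH2Cl2, 0 °C
Reagents that add atoms: methanesulfonyl chloride (CS(=O)(=O)Cl)
Why: O-Sulfonylation with retention turns the secondary carbinol into the leaving group for the ring closure.

Step 11
Reactants: 16 (3R,4S)-1-[(tert-butyldiphenylsilyl)oxy]-4-ethyl-6-methylideneoctan-3-yl methanesulfonate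
Product: 18 tert-butyl{2-[(3S,4S)-4,6-diethyl-6-methoxy-1,2-dioxan-3-yl]ethoxy}diphenylsilane (both C6 epimers), via hydroperoxy ketal 17 (not isolated)
Conditions: (i) O3, CH2Cl2/MeOH 3:1, −78 °C; N2 purge; evaporate below 20 °C; (ii) KOt-Bu, 18-crown-6, THF, 0 °C
Reagents that add atoms: ozone ([O-][O+]=O); methanol (CO)
Why: Criegee ozonolysis of the 1,1-disubstituted alkene in methanol should trap the ketone oxide as the α-methoxy hydroperoxide, whose potassium salt then displaces the secondary mesylate in a 6-exo-tet SN2 reaction with inversion at C3 (3R to 3S), closing the 1,2-dioxane; the configuration at the ketal carbon C6 is immaterial because step 12 erases it.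

Step 12
Reactants: 18 tert-butyl{2-[(3S,4S)-4,6-diethyl-6-methoxy-1,2-dioxan-3-yl]ethoxy}diphenylsilane; 19 allyltrimethylsilane
Product: 20 tert-butyl{2-[(3S,4S,6S)-4,6-diethyl-6-(prop-2-en-1-yl)-1,2-dioxan-3-yl]ethoxy}diphenylsilane
Conditions: TiCl4 (1.1 equiv), 19 (3 equiv), CH2Cl2, −78 °C
Reagents that add atoms: none
Why: Both ketal epimers should ionise (loss of the exocyclic methoxy group) to one cyclic peroxycarbenium ion, which the allylsilane captures in a Hosomi–Sakurai reaction by axial attack on the half-chair that keeps the C4 ethyl group pseudo-equatorial, so that the allyl group enters trans to the C4 ethyl group (the other face would need a 1,3-diaxial allyl/ethyl contact) and C6 becomes (S).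

Step 13
Reactants: 20 tert-butyl{2-[(3S,4S,6S)-4,6-diethyl-6-(prop-2-en-1-yl)-1,2-dioxan-3-yl]ethoxy}diphenylsilane; 21 diethyl prop-2-en-1-yl phosphate
Product: 22 (2E)-4-[(3S,5S,6S)-6-{2-[(tert-butyldiphenylsilyl)oxy]ethyl}-3,5-diethyl-1,2-dioxan-3-yl]but-2-en-1-yl diethyl phosphate
Conditions: Hoveyda–Grubbs II (5 mol %), 21 (3 equiv), CH2Cl2, 40 °C
Reagents that add atoms: none
Why: Olefin cross-metathesis of the unhindered terminal alkene with an excess of the allyl phosphate should give the E-allylic phosphate under thermodynamic control, and ruthenium alkylidenes tolerate dialkyl peroxides.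

Step 14
Reactants: 22 (2E)-4-[(3S,5S,6S)-6-{2-[(tert-butyldiphenylsilyl)oxy]ethyl}-3,5-diethyl-1,2-dioxan-3-yl]but-2-en-1-yl diethyl phosphate; 4 (S)-1-iodo-2-methylhexane
Product: 24 tert-butyl(2-{(3S,4S,6S)-6-[(2S,4S)-2-ethenyl-4-methyloctyl]-4,6-diethyl-1,2-dioxan-3-yl}ethoxy)diphenylsilane, via bis[(2S)-2-methylhexyl]zinc 23 (not isolated)
Conditions: (i) 4 (6 equiv), Et2Zn (neat), CuI (0.3 mol %), 50 °C, then EtI/Et2Zn removed in vacuo; (ii) 22, Ag(I) complex of a chiral sulfonate-tethered bidentate N-heterocyclic carbene (2.5 mol %), (CuOTf)2·C6H6 (2.5 mol %), THF, −15 °C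
Reagents that add atoms: none
Why: Iodine–zinc exchange turns 4 into dialkylzinc 23, which transmetalates to the chiral NHC–copper(I) complex; the alkylcopper species adds to the γ-carbon C2′ of the allylic phosphate anti to the leaving group, and reductive elimination from the σ-allyl copper(III) intermediate forms the C2′–C3′ bond and releases the terminal vinyl group (SN2′ with allylic transposition). The closest known reaction type is the copper-catalysed enantioselective allylic alkylation of (E)-allylic phosphates with dialkylzinc reagents under bidentate NHC ligands. No ring is closed. The new stereocentre C2′ is set by the chiral ligand (catalyst control), which differentiates the two faces of the E-alkene; the existing centres (quaternary C6 two bonds away, C4′ in the nucleophile) are remote, and the ligand antipode is available should they oppose it. The step needs γ- over α-selectivity, which the phosphate leaving group and the NHC–copper catalyst secure even at hindered termini, and it needs chemoselectivity for the allylic C–O bond over the O–O bond, which the non-basic, weakly reducing diorganozinc at −15 °C and the hindered peroxide (quaternary C6, branched C3) secure.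

Step 15
Reactants: 24 tert-butyl(2-{(3S,4S,6S)-6-[(2S,4S)-2-ethenyl-4-methyloctyl]-4,6-diethyl-1,2-dioxan-3-yl}ethoxy)diphenylsilane
Product: 25 tert-butyl(2-{(3S,4S,6S)-4,6-diethyl-6-[(2S,4S)-2-ethyl-4-methyloctyl]-1,2-dioxan-3-yl}ethoxy)diphenylsilane
Conditions: dipotassium azodicarboxylate, AcOH, MeOH/CH2Cl2, 0 °C → rt
Reagents that add atoms: none
Why: Diimide generated in the flask transfers H2 in a concerted syn fashion to the monosubstituted vinyl group and does not reduce the O–O bond, so the vinyl group becomes the ethyl branch without touching a stereocentre.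

Step 16
Reactants: 25 tert-butyl(2-{(3S,4S,6S)-4,6-diethyl-6-[(2S,4S)-2-ethyl-4-methyloctyl]-1,2-dioxan-3-yl}ethoxy)diphenylsilane
Product: 26 2-{(3S,4S,6S)-4,6-diethyl-6-[(2S,4S)-2-ethyl-4-methyloctyl]-1,2-dioxan-3-yl}ethan-1-ol
Conditions: HF·pyridine, THF/pyridine, 0 °C → rt
Reagents that add atoms: none
Why: Fluoride cleaves the Si–O bond under buffered acidic conditions, which avoids base-induced Kornblum–DeLaMare fragmentation at the C3–H of the peroxide.

Step 17
Reactants: 26 2-{(3S,4S,6S)-4,6-diethyl-6-[(2S,4S)-2-ethyl-4-methyloctyl]-1,2-dioxan-3-yl}ethan-1-ol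
Product: 27 2-{(3S,4S,6S)-4,6-diethyl-6-[(2S,4S)-2-ethyl-4-methyloctyl]-1,2-dioxan-3-yl}acetic acid
Conditions: TEMPO (0.2 equiv), PhI(OAc)2 (2.5 equiv), MeCN/H2O 1:1, rt
Reagents that add atoms: water (O)
Why: Oxoammonium (TEMPO/PhI(OAc)2) oxidation takes the primary alcohol through the aldehyde hydrate to the acid under mildly acidic conditions, which leave the O–O bond intact and avoid β-elimination of the β-peroxy aldehyde.

Compound list
1 | (R)-3-bromo-2-methylpropan-1-ol | BrC[C@H](C)CO | starting material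
2 | n-propylmagnesium chloride | CCC[Mg]Cl | starting material
3 | (S)-2-methylhexan-1-ol | CCCC[C@H](C)CO | intermediate
4 | (S)-1-iodo-2-methylhexane | CCCC[C@H](C)CI | intermediate
5 | (R)-4-benzyl-1,3-oxazolidin-2-one | O=C1N[C@H](Cc2ccccc2)CO1 | starting material
6 | butanoyl chloride | CCCC(=O)Cl | starting material
7 | (R)-4-benzyl-3-butanoyl-1,3-oxazolidin-2-one | CCCC(=O)N1[C@H](Cc2ccccc2)COC1=O | intermediate
8 | 2-(bromomethyl)but-1-ene | C=C(CC)CBr | starting material
9 | (4R)-4-benzyl-3-[(2S)-2-ethyl-4-methylidenehexanoyl]-1,3-oxazolidin-2-one | C=C(CC)C[C@H](CC)C(=O)N1[C@H](Cc2ccccc2)COC1=O | intermediate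
10 | (2S)-2-ethyl-4-methylidenehexan-1-ol | C=C(CC)C[C@H](CC)CO | intermediate
11 | (2S)-2-ethyl-4-methylidenehexanal | C=C(CC)C[C@H](CC)C=O | intermediate
12 | (4S)-3-acetyl-4-benzyl-1,3-thiazolidine-2-thione | CC(=O)N1[C@@H](Cc2ccccc2)CSC1=S | starting material
13 | (3R,4S)-1-[(4S)-4-benzyl-2-sulfanylidene-1,3-thiazolidin-3-yl]-4-ethyl-3-hydroxy-6-methylideneoctan-1-one | C=C(CC)C[C@H](CC)[C@@H](CC(=O)N1[C@@H](Cc2ccccc2)CSC1=S)O | intermediate
14 | (3R,4S)-4-ethyl-6-methylideneoctane-1,3-diol | C=C(CC)C[C@H](CC)[C@@H](CCO)O | intermediate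
15 | (3R,4S)-1-[(tert-butyldiphenylsilyl)oxy]-4-ethyl-6-methylideneoctan-3-ol | C=C(CC)C[C@H](CC)[C@@H](CCO[Si](c1ccccc1)(c1ccccc1)C(C)(C)C)O | intermediate
16 | (3R,4S)-1-[(tert-butyldiphenylsilyl)oxy]-4-ethyl-6-methylideneoctan-3-yl methanesulfonate | C=C(CC)C[C@H](CC)[C@@H](CCO[Si](c1ccccc1)(c1ccccc1)C(C)(C)C)OS(C)(=O)=O | intermediate
17 | (3R,4S)-1-[(tert-butyldiphenylsilyl)oxy]-4-ethyl-6-hydroperoxy-6-methoxyoctan-3-yl methanesulfonate (hydroperoxy ketal, both C6 epimers) | CCC(OC)(OO)C[C@H](CC)[C@@H](CCO[Si](c1ccccc1)(c1ccccc1)C(C)(C)C)OS(C)(=O)=O | intermediate (not isolated)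
18 | tert-butyl{2-[(3S,4S)-4,6-diethyl-6-methoxy-1,2-dioxan-3-yl]ethoxy}diphenylsilane (both C6 epimers) | CCC1(OC)C[C@H](CC)[C@H](CCO[Si](c2ccccc2)(c2ccccc2)C(C)(C)C)OO1 | intermediate
19 | allyltrimethylsilane | C=CC[Si](C)(C)C | starting material
20 | tert-butyl{2-[(3S,4S,6S)-4,6-diethyl-6-(prop-2-en-1-yl)-1,2-dioxan-3-yl]ethoxy}diphenylsilane | C=CC[C@@]1(CC)C[C@H](CC)[C@H](CCO[Si](c2ccccc2)(c2ccccc2)C(C)(C)C)OO1 | intermediate
21 | diethyl prop-2-en-1-yl phosphate | C=CCOP(=O)(OCC)OCC | starting material
22 | (2E)-4-[(3S,5S,6S)-6-{2-[(tert-butyldiphenylsilyl)oxy]ethyl}-3,5-diethyl-1,2-dioxan-3-yl]but-2-en-1-yl diethyl phosphate | CCOP(=O)(OCC)OC/C=C/C[C@@]1(CC)C[C@H](CC)[C@H](CCO[Si](c2ccccc2)(c2ccccc2)C(C)(C)C)OO1 | intermediate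
23 | bis[(2S)-2-methylhexyl]zinc | CCCC[C@H](C)C[Zn]C[C@@H](C)CCCC | intermediate (not isolated)
24 | tert-butyl(2-{(3S,4S,6S)-6-[(2S,4S)-2-ethenyl-4-methyloctyl]-4,6-diethyl-1,2-dioxan-3-yl}ethoxy)diphenylsilane | CCCC[C@H](C)C[C@H](C=C)C[C@@]1(CC)C[C@H](CC)[C@H](CCO[Si](c2ccccc2)(c2ccccc2)C(C)(C)C)OO1 | intermediate
25 | tert-butyl(2-{(3S,4S,6S)-4,6-diethyl-6-[(2S,4S)-2-ethyl-4-methyloctyl]-1,2-dioxan-3-yl}ethoxy)diphenylsilane | CCCC[C@H](C)C[C@H](CC)C[C@@]1(CC)C[C@H](CC)[C@H](CCO[Si](c2ccccc2)(c2ccccc2)C(C)(C)C)OO1 | intermediate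
26 | 2-{(3S,4S,6S)-4,6-diethyl-6-[(2S,4S)-2-ethyl-4-methyloctyl]-1,2-dioxan-3-yl}ethan-1-ol | CCCC[C@H](C)C[C@H](CC)C[C@@]1(CC)C[C@H](CC)[C@H](CCO)OO1 | intermediate
27 | 2-{(3S,4S,6S)-4,6-diethyl-6-[(2S,4S)-2-ethyl-4-methyloctyl]-1,2-dioxan-3-yl}acetic acid | CCCC[C@H](C)C[C@H](CC)C[C@@]1(CC)C[C@H](CC)[C@H](CC(=O)O)OO1 | target

Total step count: 17. Longest linear sequence: 15 steps (steps 3–17, from 5); the side-chain branch (steps 1–2) joins at step 14.

Steps most likely to fail

1. Step 14. What may go wrong: reductive cleavage of the O–O bond by alkylcopper or alkylzinc species, α-attack (SN2, linear product) at the neopentyl-like allyl terminus, and incomplete catalyst control over C2′ with the β-branched nucleophile. The fallback forms the same C2′–C3′ bond by a radical conjugate addition, with no organometallic nucleophile, setting out from 20 and returning at 25. Cross-metathesis of 20 with 3-acryloyl-1,3-oxazolidin-2-one (Hoveyda–Grubbs II, CH2Cl2, 40 °C) would give the (E)-N-enoyl oxazolidinone F1. Addition of the (S)-2-methylhexyl radical from iodide 4 to its β-carbon under chiral Lewis acid control (MgI2, chiral bis(oxazoline), Bu3SnH, catalytic Et3B/O2, CH2Cl2, −78 °C) would give the imide adduct F2. NaBH4 (THF/H2O) would reduce the imide to the 2-hydroxyethyl compound F3. TsCl/pyridine would give the tosylate F4, and NaBH4 in DMSO would reduce it to the ethyl compound 25.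

2. Step 12. What may go wrong: heterolysis of the ring O–O or C6–O bond by stoichiometric TiCl4 (Hock/Criegee-type fragmentation) before the weakly nucleophilic allylsilane captures the peroxycarbenium ion, with erosion of facial selectivity as the second concern. The fallback uses a stronger π-nucleophile under catalytic silyl triflate and brings in the four-carbon allylic unit directly, setting out from 18 and returning at 22 (no metathesis). A TMSOTf-catalysed vinylogous Mukaiyama addition of (E)-1-(trimethylsilyloxy)buta-1,3-diene to 18 (CH2Cl2, −78 °C), bonding through the diene terminus under the same axial-attack model, would give the (E)-enal F5. Luche reduction (NaBH4, CeCl3·7H2O, MeOH, −40 °C) would give the allylic alcohol F6. Diethyl chlorophosphate (pyridine, DMAP, CH2Cl2, 0 °C) would then give 22.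

3. Step 7. What may go wrong: poor facial selectivity when the auxiliary and the α-branched aldehyde are mismatched, and epimerisation of the aldehyde α-centre under Lewis-acidic conditions. The fallback sets the carbinol by catalyst-controlled ketone reduction, setting out from 11 and returning at 14. A Roskamp reaction of 11 with ethyl diazoacetate (SnCl2, CH2Cl2, rt) would give the β-keto ester F7. Noyori hydrogenation with a Ru(II)–(S)-BINAP catalyst (H2 at low pressure, EtOH) would give the (3R)-β-hydroxy ester F8; the sense is that known for α′-branched β-keto esters. LiAlH4 (THF, 0 °C) would reduce the ester to diol 14.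

Further compounds
F1 | step 14 | 3-{(2E)-4-[(3S,5S,6S)-6-{2-[(tert-butyldiphenylsilyl)oxy]ethyl}-3,5-diethyl-1,2-dioxan-3-yl]but-2-enoyl}-1,3-oxazolidin-2-one | O=C1OCCN1C(=O)/C=C/C[C@@]1(CC)C[C@H](CC)[C@H](CCO[Si](c2ccccc2)(c2ccccc2)C(C)(C)C)OO1
F2 | step 14 | imide adduct: analogue of 25 with CH2C(=O)-(2-oxo-1,3-oxazolidin-3-yl) in place of the C2′ ethyl group, same spatial arrangement at C2′ | CCCC[C@H](C)C[C@H](CC(=O)N1CCOC1=O)C[C@@]1(CC)C[C@H](CC)[C@H](CCO[Si](c2ccccc2)(c2ccccc2)C(C)(C)C)OO1
F3 | step 14 | primary alcohol: analogue of 25 with 2-hydroxyethyl in place of the C2′ ethyl group | CCCC[C@H](C)C[C@H](CCO)C[C@@]1(CC)C[C@H](CC)[C@H](CCO[Si](c2ccccc2)(c2ccccc2)C(C)(C)C)OO1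
F4 | step 14 | tosylate: analogue of 25 with 2-(4-methylbenzenesulfonyloxy)ethyl in place of the C2′ ethyl group | CCCC[C@H](C)C[C@H](CCOS(=O)(=O)c1ccc(C)cc1)C[C@@]1(CC)C[C@H](CC)[C@H](CCO[Si](c2ccccc2)(c2ccccc2)C(C)(C)C)OO1
F5 | step 12 | (2E)-4-[(3S,5S,6S)-6-{2-[(tert-butyldiphenylsilyl)oxy]ethyl}-3,5-diethyl-1,2-dioxan-3-yl]but-2-enal | O=C/C=C/C[C@@]1(CC)C[C@H](CC)[C@H](CCO[Si](c2ccccc2)(c2ccccc2)C(C)(C)C)OO1
F6 | step 12 | (2E)-4-[(3S,5S,6S)-6-{2-[(tert-butyldiphenylsilyl)oxy]ethyl}-3,5-diethyl-1,2-dioxan-3-yl]but-2-en-1-ol | OC/C=C/C[C@@]1(CC)C[C@H](CC)[C@H](CCO[Si](c2ccccc2)(c2ccccc2)C(C)(C)C)OO1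
F7 | step 7 | ethyl (4S)-4-ethyl-6-methylidene-3-oxooctanoate | C=C(CC)C[C@H](CC)C(=O)CC(=O)OCC
F8 | step 7 | ethyl (3R,4S)-4-ethyl-3-hydroxy-6-methylideneoctanoate | C=C(CC)C[C@H](CC)[C@@H](CC(=O)OCC)O
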